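## Structural features

- The target (C22H24O9) is a furanoheliangolide. Its ten-membered carbocycle C1–C10 (germacrane numbering; C14 is the methyl on C10, C15 the methyl on C4) is bridged by an oxygen from C3 to C10. C1(=O), C2, C3, that oxygen and C10 therefore form a 3(2H)-furanone, whose C2=C3 bond is conjugated with the Z-configured C4=C5 bond.
- An α-methylene-γ-butyrolactone (O on C6, C11 on C7, C12 carbonyl, C13 methylidene) is fused to C6/C7. The SMILES is read as 6S,7S, which puts H6 and H7 on the same face (cis-fused lactone).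
- Five contiguous stereocentres run from C6 to C10: 6S, 7S, 8S, 9S and the quaternary 10R (C14, ring oxygen, C1, C9). In the C6–C10 zigzag, the oxygen on C8 is anti to C11 on C7 and anti to the hydroxyl on C9; that hydroxyl is syn to the ring oxygen on C10.
- C8 carries an (E)-2-(acetoxymethyl)but-2-enoate and C9 a free secondary hydroxyl, so O8 and O9 have to be told apart.
- Fragile groups: the methylene lactone (Michael acceptor), the allylic acetate/enoate of the side chain (SN2' and zerovalent-palladium ionisation), the O8 ester next to a free hydroxyl (acyl migration), the Z-olefin, and the β-hydroxy ketone C9(OH)–C10–C1(=O), which can open by retro-aldol because its enolate is an aromatic 3-oxidofuran.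
- The real difficulty is the strained oxygen-bridged ten-membered ring together with the C9/C10 pair, one of which is quaternary.
- The key step exploits exactly that: C1, C2, C3, O and C10 are a dearomatised 2-methyl-3-hydroxyfuran, and C9–C10 is the aldol bond between the furan carbon C10 and a C9 aldehyde.

## Logic of the disconnections

In one sentence: 31 is made by a ring-closing, dearomatising Mukaiyama aldol addition within the furyl aldehyde 29.

**31 ⇒ 29 (via 30).** Cut: C9–C10. Reason: it is the aldol bond of the β-hydroxy ketone, and C10 is the nucleophilic carbon of the silyloxyfuran hidden in the furanone. Gain: the ten-membered ring, the oxygen bridge, the quaternary centre and the carbinol all disappear, leaving a monocyclic lactone with a flat furan and an aldehyde. Demand: the forward step must close a strained ring under high dilution, choose one furan face and one aldehyde face, spare the methylene lactone and the side-chain ester, and deliver the free O9–H without acyl migration.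

**29 ⇒ 21 + 28.** Cut: the sp2–sp2 bond C3–C4. Reason: the whole furan is joined in one convergent coupling, and the Z geometry of C4=C5 is carried by the vinyl iodide. Gain: 28 is an achiral furan made in three steps; 21 holds all the chirality. Demand: coupling near room temperature with retention of olefin geometry, in the presence of an aldehyde and an allylic acetate.

**21 ⇒ 20 ⇒ 12 + 18 (via 19).** Cuts: the oxidation level at C9, then the ester bond O8–C(=O). Reason: the side chain is put on before ring closure, so O8 and O9 never have to be distinguished on the macrocycle. Gain: 18 is achiral and made separately. Demand: the oxidation must not epimerise C8, and only O8 may be acylated (O9 is silylated).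

**12 ⇒ 11 ⇒ 10.** Cuts: the O9–Si bond and the isopropylidene acetal. Reason: the 8,9-diol arrives protected from the chiral pool. Demand: primary-selective silylation, and no migration of the lactone from O6 to O8 while the diol is free.

**10 ⇒ 4 + 8 (via 9).** Cuts: C6–C7 and the lactone bond C12–O6. Reason: a 2-(bromomethyl)acrylate allylation makes the methylene lactone and sets C6 and C7 in one event from the bought centre C8. Gain: two small fragments. Demand: syn addition (cis-lactone) and the correct face of the allyl unit relative to C8.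

**4 ⇒ 3 ⇒ 1 + 2.** Cuts: the C13–Br bond with allylic transposition, then C7–C11. Reason: Morita–Baylis–Hillman logic gives the acrylate unit directly on the chiral-pool aldehyde. Demand: Z-selective transposition, no loss of configuration at C8.

**8 ⇒ 7 ⇒ 5 (via 6).** Cuts: the oxidation level at C6 and the C4–I bond. Demand: the directed trans-hydroalumination must fix the Z geometry that later becomes C4=C5.

**18 ⇒ 17 ⇒ 15 ⇒ 13 + 14 (via 16).** Cuts: the tert-butyl ester, the 1,3-acetoxy shift, and the C–C bond between acrylate and acetaldehyde. Demand: E geometry (methyl trans to the ester).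

**28 ⇒ 26 ⇒ 25 ⇒ 22 + 23 (via 27 and 24).** Cuts: C3–Sn, O–Si, and the furanone ring (formylation/cyclodehydration). Demand: metalation at the only free α-position of the furan.

## Other disconnections considered

**Alternative 1:** the first idea. Cut C6–C7 and the lactone C–O bond last. Forward key step: intramolecular Barbier-type allylation (zinc, or CrCl2 with divalent chromium) of the seco bromide aldehyde A1, which already contains the furanone; the ring and the lactone close together. Grounds for not choosing it:
- C9 and C10 must first be set in a separate intermolecular furanone aldol that has its own facial problem.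
- O8 and O9 must be protected and later told apart on the macrocycle.
- C6 and C7 would be formed inside a medium-ring transition state, where the simple chair rule that favours the syn (cis-lactone) product no longer applies with confidence.
- It is longer, and it does not use the furan as a building block.

**Alternative 2:** cut the O–C3 bond. Forward key step: transannular 5-endo oxa-Michael addition (for example Ph3PAuNTf2, monovalent gold) of the C10 hydroxyl onto the ten-membered ynone A2. Grounds for not choosing it:
- A2 holds a linear C1–C2≡C3–C4 unit next to a Z-olefin and a cis-fused lactone in a ten-membered ring, so strain is moved into the precursor.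
- The tertiary carbinol C10 needs its own asymmetric step.
- Three oxygen functions (O8, O9, O10) need distinction.
- The ring still has to be closed by another reaction, and extra redox steps are added.

**Alternative 3:** cut C4=C5. Forward key step: intramolecular vinylogous aldol condensation of the 5-ethylfuranone aldehyde A3 (the CH2 of the ethyl group attacks the C5 aldehyde, then dehydration). Grounds for not choosing it:
- The basic conditions that enolise the ethyl group also threaten C6 (α to the aldehyde), the retro-aldol-prone C9–C10 bond and the methylene lactone.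
- The Z geometry is only enforced once the ring exists.
- C9/C10 again come from a separate aldol.
- The count of steps and protecting groups is higher.

Key step: step 17

Remarks on the chemistry:
- The SMILES is taken literally as 6S,7S,8S,9S,10R with a cis-fused lactone.
- Aldehyde 1 is taken as the commercial solution, distilled before use.

## Steps

Step 1
Reactants: 1 (4R)-2,2-dimethyl-1,3-dioxolane-4-carbaldehyde; 2 methyl acrylate
Product: 3 methyl 2-{[(4R)-2,2-dimethyl-1,3-dioxolan-4-yl](hydroxy)methyl}prop-2-enoate (both carbinol epimers)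
Conditions: DABCO (0.5 equiv), dioxane/H2O 1:1, rt, 48 h
Reagents that add atoms: none
Why: Morita–Baylis–Hillman reaction. The new carbinol centre is removed in step 2, so its configuration is irrelevant; the dioxolane centre (later C8) is bought and should survive the neutral amine catalysis.

Step 2
Reactants: 3 methyl 2-{[(4R)-2,2-dimethyl-1,3-dioxolan-4-yl](hydroxy)methyl}prop-2-enoate
Product: 4 methyl (2Z)-2-(bromomethyl)-3-[(4S)-2,2-dimethyl-1,3-dioxolan-4-yl]prop-2-enoate
Conditions: NBS, Me2S, CH2Cl2, 0 °C to rt
Reagents that add atoms: N-bromosuccinimide O=C1CCC(=O)N1Br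
Why: Corey–Kim-type activation of the allylic alcohol followed by SN2' delivery of bromide. This should give the conjugated trisubstituted Z-bromide (dioxolane cis to CH2Br); the acid-free conditions keep the acetonide.

Step 3
Reactants: 5 but-2-yn-1-ol
Product: 7 (2Z)-3-iodobut-2-en-1-ol, via cyclic vinylalanate 6 (not isolated)
Conditions: NaAlH2(OCH2CH2OCH3)2, Et2O, 0 °C to rt; then I2, THF, −78 °C
Reagents that add atoms: iodine II
Why: Alkoxide-directed trans-hydroalumination of the propargylic alcohol puts aluminium on C3 inside a five-membered ring. Iodinolysis with retention fixes iodine cis to the CH2OH group, which is the geometry that becomes Z-C4=C5.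

Step 4
Reactants: 7 (2Z)-3-iodobut-2-en-1-ol
Product: 8 (2Z)-3-iodobut-2-enal
Conditions: MnO2, CH2Cl2, rt, dark; used at once
Reagents that add atoms: none
Why: Neutral heterogeneous oxidation of the allylic alcohol. No acid, base or light is present that could isomerise the Z-iodoenal.

Step 5
Reactants: 4 methyl (2Z)-2-(bromomethyl)-3-[(4S)-2,2-dimethyl-1,3-dioxolan-4-yl]prop-2-enoate; 8 (2Z)-3-iodobut-2-enal
Product: 10 (4S,5R)-4-[(4S)-2,2-dimethyl-1,3-dioxolan-4-yl]-5-[(1Z)-2-iodoprop-1-en-1-yl]-3-methylideneoxolan-2-one, via hydroxy ester 9 (not isolated)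
Conditions: In powder, THF/H2O 1:1, rt; work-up; then CSA (5 mol %), toluene, 4 Å MS, 40 °C
Reagents that add atoms: none
Why: Barbier-type allylation. The allylindium adds through its γ-carbon (C7) in a chair transition state; because the dioxolanyl group is cis to the CH2–metal carbon, the syn adduct should form and close to the cis-lactone (sets C6). The face of the allyl unit is set by C8: with H8 in the olefin plane to avoid allylic strain, the aldehyde should add anti to the C8–C9 bond with the C8 oxygen outside, which corresponds to 7S.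

Step 6
Reactants: 10 (4S,5R)-4-[(4S)-2,2-dimethyl-1,3-dioxolan-4-yl]-5-[(1Z)-2-iodoprop-1-en-1-yl]-3-methylideneoxolan-2-one
Product: 11 (4R,5R)-4-[(1S)-1,2-dihydroxyethyl]-5-[(1Z)-2-iodoprop-1-en-1-yl]-3-methylideneoxolan-2-one
Conditions: AcOH/H2O 4:1, 35 °C
Reagents that add atoms: none
Why: Acid-catalysed hydrolysis of the terminal isopropylidene acetal. Weak acid and mild temperature are chosen so that the lactone does not migrate from O6 to O8 (the change of descriptor at the ring carbon is only a priority effect).

Step 7
Reactants: 11 (4R,5R)-4-[(1S)-1,2-dihydroxyethyl]-5-[(1Z)-2-iodoprop-1-en-1-yl]-3-methylideneoxolan-2-one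
Product: 12 (4R,5R)-4-[(1S)-1-hydroxy-2-(triethylsilyloxy)ethyl]-5-[(1Z)-2-iodoprop-1-en-1-yl]-3-methylideneoxolan-2-one
Conditions: Et3SiCl (1.05 equiv), imidazole, CH2Cl2, −40 °C
Reagents that add atoms: chlorotriethylsilane CC[Si](Cl)(CC)CC
Why: Silylation of the less hindered primary hydroxyl at low temperature. It leaves only O8 free for step 11 and installs the group that step 12 turns directly into the aldehyde.

Step 8
Reactants: 13 tert-butyl acrylate; 14 acetaldehyde
Product: 15 tert-butyl 3-hydroxy-2-methylidenebutanoate (racemic)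
Conditions: DABCO (0.2 equiv), neat, rt, 5 d
Reagents that add atoms: none
Why: Morita–Baylis–Hillman reaction of a simple aliphatic aldehyde. The stereocentre is removed in step 9.

Step 9
Reactants: 15 tert-butyl 3-hydroxy-2-methylidenebutanoate
Product: 17 tert-butyl (2E)-2-(acetoxymethyl)but-2-enoate, via secondary acetate 16 (not isolated)
Conditions: Ac2O, Et3N, DMAP (cat.), THF, 0 °C to rt; then DABCO (20 mol %), 65 °C
Reagents that add atoms: acetic anhydride CC(=O)OC(C)=O
Why: Acetylation, then amine-catalysed SN2'/SN2' transposition of the acetate. Equilibration should favour the conjugated trisubstituted olefin with the methyl group trans to the ester (E), as the target requires.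

Step 10
Reactants: 17 tert-butyl (2E)-2-(acetoxymethyl)but-2-enoate
Product: 18 (2E)-2-(acetoxymethyl)but-2-enoic acid
Conditions: TFA/CH2Cl2 1:4, 0 °C to rt
Reagents that add atoms: none
Why: Acidolysis of the tert-butyl ester with loss of isobutene. The primary acetate and the olefin geometry are not affected by anhydrous acid.

Step 11
Reactants: 12 (4R,5R)-4-[(1S)-1-hydroxy-2-(triethylsilyloxy)ethyl]-5-[(1Z)-2-iodoprop-1-en-1-yl]-3-methylideneoxolan-2-one; 18 (2E)-2-(acetoxymethyl)but-2-enoic acid
Product: 20 (1S)-1-[(2R,3S)-2-[(1Z)-2-iodoprop-1-en-1-yl]-4-methylidene-5-oxooxolan-3-yl]-2-(triethylsilyloxy)ethyl (2E)-2-(acetoxymethyl)but-2-enoate, via mixed anhydride 19 (not isolated)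
Conditions: 2,4,6-Cl3C6H2COCl, Et3N, toluene, 0 °C to rt; then 12, DMAP (0.5 equiv), rt
Reagents that add atoms: none
Why: Yamaguchi esterification of the only free hydroxyl (O8). The C–O8 bond is not touched, so C8 keeps its configuration, and the E-enoate is the stable isomer under acyl-transfer conditions.

Step 12
Reactants: 20 (1S)-1-[(2R,3S)-2-[(1Z)-2-iodoprop-1-en-1-yl]-4-methylidene-5-oxooxolan-3-yl]-2-(triethylsilyloxy)ethyl (2E)-2-(acetoxymethyl)but-2-enoate
Product: 21 (1S)-1-[(2R,3S)-2-[(1Z)-2-iodoprop-1-en-1-yl]-4-methylidene-5-oxooxolan-3-yl]-2-oxoethyl (2E)-2-(acetoxymethyl)but-2-enoate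
Conditions: (COCl)2, DMSO, CH2Cl2, −78 to −40 °C; then Et3N, −78 to −20 °C
Reagents that add atoms: none
Why: Swern oxidation applied directly to the primary triethylsilyl ether. The chlorosulfonium salt cleaves the primary Si–O bond and the alkoxysulfonium ylide collapses to the aldehyde, so no free 9-hydroxy 8-ester (acyl migration) is handled. Low temperature and brief base contact protect C8.

Step 13
Reactants: 22 3-hydroxybutan-2-one (racemic); 23 ethyl formate
Product: 25 2-methylfuran-3(2H)-one (racemic), via 4-hydroxy-3-oxopentanal 24 (not isolated)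
Conditions: NaH (2.2 equiv), Et2O, 0 °C to rt; then 3 M aq. HCl, 0 °C
Reagents that add atoms: none
Why: Crossed Claisen formylation at the methyl ketone (the only site that gives a stabilised β-keto aldehyde enolate), then acid-catalysed cyclodehydration of the hydroxy keto aldehyde to the 3(2H)-furanone.

Step 14
Reactants: 25 2-methylfuran-3(2H)-one
Product: 26 triisopropyl[(2-methylfuran-3-yl)oxy]silane
Conditions: i-Pr3SiOTf, Et3N, CH2Cl2, 0 °C
Reagents that add atoms: triisopropylsilyl trifluoromethanesulfonate CC(C)[Si](C(C)C)(C(C)C)OS(=O)(=O)C(F)(F)F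
Why: Soft enolisation and O-silylation. Loss of the C2 proton gives the aromatic 3-silyloxyfuran, which erases the racemic stereocentre.

Step 15
Reactants: 26 triisopropyl[(2-methylfuran-3-yl)oxy]silane
Product: 28 tributyl[5-methyl-4-(triisopropylsilyloxy)furan-2-yl]stannane, via 5-lithiofuran 27 (not isolated)
Conditions: n-BuLi, THF, −78 to 0 °C; then Bu3SnCl, −78 °C to rt
Reagents that add atoms: tributyltin chloride CCCC[Sn](Cl)(CCCC)CCCC
Why: α-Lithiation of the furan at its only free α-position (the future C3), then stannylation. The bulky silyloxy group is a poor director towards the β-position.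

Step 16
Reactants: 21 (1S)-1-[(2R,3S)-2-[(1Z)-2-iodoprop-1-en-1-yl]-4-methylidene-5-oxooxolan-3-yl]-2-oxoethyl (2E)-2-(acetoxymethyl)but-2-enoate; 28 tributyl[5-methyl-4-(triisopropylsilyloxy)furan-2-yl]stannane
Product: 29 (1S)-1-[(2S,3S)-2-{(1Z)-2-[5-methyl-4-(triisopropylsilyloxy)furan-2-yl]prop-1-en-1-yl}-4-methylidene-5-oxooxolan-3-yl]-2-oxoethyl (2E)-2-(acetoxymethyl)but-2-enoate
Conditions: Cu(O2C-C4H3S) (copper thiophene-2-carboxylate, monovalent copper, 1.5 equiv), NMP, 0 °C to rt, dark; filtered through neutral alumina and used at once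
Reagents that add atoms: none
Why: Copper-mediated Stille-type coupling of a vinyl iodide with a 2-furylstannane. It runs near room temperature with retention of the Z geometry, and without palladium the side-chain allylic acetate is not ionised; the aldehyde is tolerated.

Step 17
Reactants: 29 (1S)-1-[(2S,3S)-2-{(1Z)-2-[5-methyl-4-(triisopropylsilyloxy)furan-2-yl]prop-1-en-1-yl}-4-methylidene-5-oxooxolan-3-yl]-2-oxoethyl (2E)-2-(acetoxymethyl)but-2-enoate
Product: 31 (2Z,4S,8S,9S,10S,11R)-10-hydroxy-2,11-dimethyl-7-methylidene-6,12-dioxo-5,14-dioxatricyclo[9.2.1.0^4,8]tetradeca-1(13),2-dien-9-yl (2E)-2-(acetoxymethyl)but-2-enoate, via difluoroboryl aldolate 30 (not isolated)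
Conditions: BF3·OEt2 (2 equiv), CH2Cl2, −78 °C, 29 added over 4 h to 1 mM; then sat. aq. NaHCO3, −78 °C to rt
Reagents that add atoms: none
Why: BF3 binds the C9 aldehyde; C10 of the silyloxyfuran (β-carbon of the silyl enol ether and α to the ring oxygen) attacks it, and the silyloxocarbenium ion loses its silyl group to fluoride, which leaves the 3(2H)-furanone and the O9–BF2 aldolate. The closest known reaction is the Mukaiyama aldol addition of 3-silyloxyfurans to aldehydes at C2, here run as a ring closure. The new C9–C10 bond closes the ten-membered carbocycle in a 10-exo-trig sense at the carbonyl (9-exo-trig when counted through the furan oxygen), with the enol double bond inside the new ring. C10: the furan is flat, so its configuration is decided by the face that C9 can reach; the one-atom oxygen bridge forces C8 to sit above the furan oxygen, and inspection of the geometry suggests that only on the face leading to 10R do H6 and H8 point at the furan while the lactone and the C8 ester stay outside. C9: with the C8–O bond antiperiplanar to the aldehyde C=O and C7 anti to the forming bond (Cornforth or polar Felkin–Anh arrangement; BF3 and an acyloxy group do not chelate), attack should give the 8,9-anti relationship, 9S. The two preferences are expected to reinforce each other, with the aldehyde oxygen on the C1 side and H9 facing the C14 methyl. Chemoselectivity should be secured by the much higher electrophilicity of the BF3-bound aldehyde compared with the methylene lactone and the enoate, by C10 being the most nucleophilic furan carbon, and by the 1 mM concentration against oligomerisation. The aldolate stays boron-bound until work-up, so retro-aldol opening is not expected and the free O9–H of the target is released directly.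

## Compound list

1 | (4R)-2,2-dimethyl-1,3-dioxolane-4-carbaldehyde | O=C[C@H]1COC(C)(C)O1 | starting material
2 | methyl acrylate | C=CC(=O)OC | starting material
3 | methyl 2-{[(4R)-2,2-dimethyl-1,3-dioxolan-4-yl](hydroxy)methyl}prop-2-enoate (both carbinol epimers) | COC(=O)C(=C)C(O)[C@H]1COC(C)(C)O1 | intermediate
4 | methyl (2Z)-2-(bromomethyl)-3-[(4S)-2,2-dimethyl-1,3-dioxolan-4-yl]prop-2-enoate | COC(=O)/C(CBr)=C/[C@H]1COC(C)(C)O1 | intermediate
5 | but-2-yn-1-ol | CC#CCO | starting material
6 | sodium 2,2-bis(2-methoxyethoxy)-3-methyl-2,5-dihydro-1,2-oxaluminol-2-uide (cyclic vinylalanate) | CC1=CCO[Al-]1(OCCOC)OCCOC.[Na+] | intermediate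
7 | (2Z)-3-iodobut-2-en-1-ol | C/C(I)=C/CO | intermediate
8 | (2Z)-3-iodobut-2-enal | C/C(I)=C/C=O | intermediate
9 | methyl (3S,4R,5Z)-3-[(4S)-2,2-dimethyl-1,3-dioxolan-4-yl]-4-hydroxy-6-iodo-2-methylidenehept-5-enoate | COC(=O)C(=C)[C@@H]([C@@H](O)/C=C(/C)I)[C@H]1COC(C)(C)O1 | intermediate
10 | (4S,5R)-4-[(4S)-2,2-dimethyl-1,3-dioxolan-4-yl]-5-[(1Z)-2-iodoprop-1-en-1-yl]-3-methylideneoxolan-2-one | C=C1C(=O)O[C@@H](/C=C(/C)I)[C@H]1[C@H]2COC(C)(C)O2 | intermediate
11 | (4R,5R)-4-[(1S)-1,2-dihydroxyethyl]-5-[(1Z)-2-iodoprop-1-en-1-yl]-3-methylideneoxolan-2-one | C=C1C(=O)O[C@@H](/C=C(/C)I)[C@H]1[C@H](O)CO | intermediate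
12 | (4R,5R)-4-[(1S)-1-hydroxy-2-(triethylsilyloxy)ethyl]-5-[(1Z)-2-iodoprop-1-en-1-yl]-3-methylideneoxolan-2-one | C=C1C(=O)O[C@@H](/C=C(/C)I)[C@H]1[C@H](O)CO[Si](CC)(CC)CC | intermediate
13 | tert-butyl acrylate | C=CC(=O)OC(C)(C)C | starting material
14 | acetaldehyde | CC=O | starting material
15 | tert-butyl 3-hydroxy-2-methylidenebutanoate (racemic) | CC(O)C(=C)C(=O)OC(C)(C)C | intermediate
16 | tert-butyl 3-acetoxy-2-methylidenebutanoate (racemic) | CC(OC(C)=O)C(=C)C(=O)OC(C)(C)C | intermediate
17 | tert-butyl (2E)-2-(acetoxymethyl)but-2-enoate | C/C=C(\COC(C)=O)C(=O)OC(C)(C)C | intermediate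
18 | (2E)-2-(acetoxymethyl)but-2-enoic acid | C/C=C(\COC(C)=O)C(=O)O | intermediate
19 | (2E)-2-(acetoxymethyl)but-2-enoic 2,4,6-trichlorobenzoic anhydride | C/C=C(\COC(C)=O)C(=O)OC(=O)c1c(Cl)cc(Cl)cc1Cl | intermediate
20 | (1S)-1-[(2R,3S)-2-[(1Z)-2-iodoprop-1-en-1-yl]-4-methylidene-5-oxooxolan-3-yl]-2-(triethylsilyloxy)ethyl (2E)-2-(acetoxymethyl)but-2-enoate | C=C1C(=O)O[C@@H](/C=C(/C)I)[C@H]1[C@H](OC(=O)/C(=C/C)COC(C)=O)CO[Si](CC)(CC)CC | intermediate
21 | (1S)-1-[(2R,3S)-2-[(1Z)-2-iodoprop-1-en-1-yl]-4-methylidene-5-oxooxolan-3-yl]-2-oxoethyl (2E)-2-(acetoxymethyl)but-2-enoate | C=C1C(=O)O[C@@H](/C=C(/C)I)[C@H]1[C@H](OC(=O)/C(=C/C)COC(C)=O)C=O | intermediate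
22 | 3-hydroxybutan-2-one (racemic) | CC(O)C(C)=O | starting material
23 | ethyl formate | CCOC=O | starting material
24 | 4-hydroxy-3-oxopentanal (present as its sodium enolate) | CC(O)C(=O)CC=O | intermediate
25 | 2-methylfuran-3(2H)-one (racemic) | CC1OC=CC1=O | intermediate
26 | triisopropyl[(2-methylfuran-3-yl)oxy]silane | Cc1occc1O[Si](C(C)C)(C(C)C)C(C)C | intermediate
27 | [5-methyl-4-(triisopropylsilyloxy)furan-2-yl]lithium | [Li]c1cc(O[Si](C(C)C)(C(C)C)C(C)C)c(C)o1 | intermediate
28 | tributyl[5-methyl-4-(triisopropylsilyloxy)furan-2-yl]stannane | CCCC[Sn](CCCC)(CCCC)c1cc(O[Si](C(C)C)(C(C)C)C(C)C)c(C)o1 | intermediate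
29 | (1S)-1-[(2S,3S)-2-{(1Z)-2-[5-methyl-4-(triisopropylsilyloxy)furan-2-yl]prop-1-en-1-yl}-4-methylidene-5-oxooxolan-3-yl]-2-oxoethyl (2E)-2-(acetoxymethyl)but-2-enoate | C=C1C(=O)O[C@@H](/C=C(/C)c2cc(O[Si](C(C)C)(C(C)C)C(C)C)c(C)o2)[C@H]1[C@H](OC(=O)/C(=C/C)COC(C)=O)C=O | intermediate
30 | O9-difluoroboryl ether of 31 (difluoroboryl aldolate) | C=C1C(=O)O[C@H]2/C=C(/C)C3=CC(=O)[C@](C)(O3)[C@@H](OB(F)F)[C@@H](OC(=O)/C(=C/C)COC(C)=O)[C@@H]12 | intermediate
31 | (2Z,4S,8S,9S,10S,11R)-10-hydroxy-2,11-dimethyl-7-methylidene-6,12-dioxo-5,14-dioxatricyclo[9.2.1.0^4,8]tetradeca-1(13),2-dien-9-yl (2E)-2-(acetoxymethyl)but-2-enoate | C=C1C(=O)O[C@H]2/C=C(/C)C3=CC(=O)[C@](C)(O3)[C@@H](O)[C@@H](OC(=O)/C(=C/C)COC(C)=O)[C@@H]12 | target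

## Step count and least certain steps

Total step count: 17. Longest linear sequence: 9 (steps 1, 2, 5, 6, 7, 11, 12, 16, 17).

**Step 17 (key step).** Most likely failure: poor facial selectivity at the furan (closure to the ring with the opposite configuration at C10), or no closure at all, with intermolecular aldol addition or protodesilylation of the silyloxyfuran taking over. The transition state is a strained bridged arrangement and the preference for 10R rests on conformational reasoning alone. Fallback, setting out from 21 and 28 and coming back at 31: the order of the two bond formations between these partners is reversed. An intermolecular BF3·OEt2 Mukaiyama aldol addition of 28 to 21 forms C9–C10 first (C9 under acyclic Felkin–Anh control, the C10 epimers separated) and gives the seco stannane (1S,2S)-2-hydroxy-1-[(2R,3S)-2-[(1Z)-2-iodoprop-1-en-1-yl]-4-methylidene-5-oxooxolan-3-yl]-2-[(2R)-2-methyl-3-oxo-5-(tributylstannyl)-2,3-dihydrofuran-2-yl]ethyl (2E)-2-(acetoxymethyl)but-2-enoate F1. The ring is then closed at C3–C4 by an intramolecular copper-mediated Stille coupling (copper thiophene-2-carboxylate, NMP, 1 mM), which gives 31.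

**Step 5.** Most likely failure: addition to the wrong face of the allyl unit relative to C8, or Z-to-E isomerisation of 8 in the aqueous metal medium. The 1,2-induction from a dioxolanyl group is modest and β-iodoenals isomerise easily. Fallback, setting out from 4 (with 8) and coming back at 10: the substrate-controlled Barbier reaction is replaced by a catalyst-controlled allylboration. Borylation of 4 (B2pin2, Pd2(dba)3 with zerovalent palladium, toluene, 50 °C) gives methyl (2E)-3-[(4S)-2,2-dimethyl-1,3-dioxolan-4-yl]-2-[(4,4,5,5-tetramethyl-1,3,2-dioxaborolan-2-yl)methyl]prop-2-enoate F2. Its addition to 8 under a chiral BINOL-derived phosphoric acid (toluene, −30 °C) runs through a closed chair in which the catalyst selects the aldehyde face and, through the chair, C7. Acid lactonisation of the resulting 9 gives 10.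

**Step 16.** Most likely failure: degradation of the α-acyloxy aldehyde (epimerisation at C8) or protodestannylation of 28 before the hindered 2-iodopropenyl group couples, because the medium contains a Lewis-acidic copper carboxylate. Fallback, setting out from 20 (with 28) and coming back at 29: the coupling is done one stage earlier and the aldehyde is made afterwards. The same copper-mediated coupling of 20 with 28 gives the silyl ether (1S)-1-[(2S,3S)-2-{(1Z)-2-[5-methyl-4-(triisopropylsilyloxy)furan-2-yl]prop-1-en-1-yl}-4-methylidene-5-oxooxolan-3-yl]-2-(triethylsilyloxy)ethyl (2E)-2-(acetoxymethyl)but-2-enoate F3. Buffered HF·pyridine (THF/pyridine, 0 °C) removes only the primary triethylsilyl group and gives the alcohol (1S)-2-hydroxy-1-[(2S,3S)-2-{(1Z)-2-[5-methyl-4-(triisopropylsilyloxy)furan-2-yl]prop-1-en-1-yl}-4-methylidene-5-oxooxolan-3-yl]ethyl (2E)-2-(acetoxymethyl)but-2-enoate F4. Parikh–Doering oxidation (SO3·pyridine, DMSO, i-Pr2NEt, 0 °C) then gives 29.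

**Step 12.** Most likely failure: incomplete cleavage-oxidation of the silyl ether, or epimerisation at C8 during the amine stage. The direct oxidation needs warming to −40 °C, and the new aldehyde has an acidic α-hydrogen next to an acyloxy group. Fallback, setting out from 20 and coming back at 21: deprotection and oxidation are separated. HF·pyridine/pyridine in THF at 0 °C gives the alcohol (1S)-2-hydroxy-1-[(2R,3S)-2-[(1Z)-2-iodoprop-1-en-1-yl]-4-methylidene-5-oxooxolan-3-yl]ethyl (2E)-2-(acetoxymethyl)but-2-enoate F5. It is kept cold to limit O8-to-O9 acyl migration and oxidised at once with Dess–Martin periodinane/NaHCO3 to 21.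

**Step 13.** Most likely failure: low conversion through self-condensation of 22 under NaH, and polymerisation of the volatile furanone during the aqueous acid stage. Fallback, setting out from 22 and coming back at 25: the formyl unit is brought in as an enaminone. Heating 22 with N,N-dimethylformamide dimethyl acetal (neat, 80 °C) gives (1E)-1-(dimethylamino)-4-hydroxypent-1-en-3-one F6. Dilute HCl in THF cyclises it with loss of dimethylamine to 25.

## Further compounds

F1 | step 17 | (1S,2S)-2-hydroxy-1-[(2R,3S)-2-[(1Z)-2-iodoprop-1-en-1-yl]-4-methylidene-5-oxooxolan-3-yl]-2-[(2R)-2-methyl-3-oxo-5-(tributylstannyl)-2,3-dihydrofuran-2-yl]ethyl (2E)-2-(acetoxymethyl)but-2-enoate | C=C1C(=O)O[C@@H](/C=C(/C)I)[C@H]1[C@H](OC(=O)/C(=C/C)COC(C)=O)[C@H](O)[C@@]1(C)OC(=CC1=O)[Sn](CCCC)(CCCC)CCCC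
F2 | step 5 | methyl (2E)-3-[(4S)-2,2-dimethyl-1,3-dioxolan-4-yl]-2-[(4,4,5,5-tetramethyl-1,3,2-dioxaborolan-2-yl)methyl]prop-2-enoate | COC(=O)/C(CB1OC(C)(C)C(C)(C)O1)=C/[C@H]2COC(C)(C)O2
F3 | step 16 | (1S)-1-[(2S,3S)-2-{(1Z)-2-[5-methyl-4-(triisopropylsilyloxy)furan-2-yl]prop-1-en-1-yl}-4-methylidene-5-oxooxolan-3-yl]-2-(triethylsilyloxy)ethyl (2E)-2-(acetoxymethyl)but-2-enoate | C=C1C(=O)O[C@@H](/C=C(/C)c2cc(O[Si](C(C)C)(C(C)C)C(C)C)c(C)o2)[C@H]1[C@H](OC(=O)/C(=C/C)COC(C)=O)CO[Si](CC)(CC)CC
F4 | step 16 | (1S)-2-hydroxy-1-[(2S,3S)-2-{(1Z)-2-[5-methyl-4-(triisopropylsilyloxy)furan-2-yl]prop-1-en-1-yl}-4-methylidene-5-oxooxolan-3-yl]ethyl (2E)-2-(acetoxymethyl)but-2-enoate | C=C1C(=O)O[C@@H](/C=C(/C)c2cc(O[Si](C(C)C)(C(C)C)C(C)C)c(C)o2)[C@H]1[C@H](OC(=O)/C(=C/C)COC(C)=O)CO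
F5 | step 12 | (1S)-2-hydroxy-1-[(2R,3S)-2-[(1Z)-2-iodoprop-1-en-1-yl]-4-methylidene-5-oxooxolan-3-yl]ethyl (2E)-2-(acetoxymethyl)but-2-enoate | C=C1C(=O)O[C@@H](/C=C(/C)I)[C@H]1[C@H](OC(=O)/C(=C/C)COC(C)=O)CO
F6 | step 13 | (1E)-1-(dimethylamino)-4-hydroxypent-1-en-3-one | CC(O)C(=O)/C=C/N(C)C
A1 | alternative 1 | methyl (2Z,4S,5S)-2-(bromomethyl)-4,5-bis(tert-butyldimethylsilyloxy)-5-{(2R)-2-methyl-3-oxo-5-[(2Z)-4-oxobut-2-en-2-yl]-2,3-dihydrofuran-2-yl}pent-2-enoate | O=C/C=C(/C)C1=CC(=O)[C@](C)(O1)[C@@H](O[Si](C)(C)C(C)(C)C)[C@@H](O[Si](C)(C)C(C)(C)C)/C=C(\CBr)C(=O)OC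
A2 | alternative 2 | (6S,7S,8S,9S,10R)-8-(tert-butyldimethylsilyloxy)-9,10-dihydroxy-1-oxogermacra-4Z,11(13)-dien-2-yn-12,6-olide | C=C1C(=O)O[C@H]2/C=C(/C)C#CC(=O)[C@](C)(O)[C@@H](O)[C@@H](O[Si](C)(C)C(C)(C)C)[C@@H]12
A3 | alternative 3 | (2R,3S)-3-{(1S,2S)-1,2-bis(tert-butyldimethylsilyloxy)-2-[(2R)-5-ethyl-2-methyl-3-oxo-2,3-dihydrofuran-2-yl]ethyl}-4-methylidene-5-oxooxolane-2-carbaldehyde | CCC1=CC(=O)[C@](C)(O1)[C@@H](O[Si](C)(C)C(C)(C)C)[C@@H](O[Si](C)(C)C(C)(C)C)[C@H]1C(=C)C(=O)O[C@H]1C=O
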